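**Retrosynthetic overview**

1. The target is two copies of one (2R)-2,3-cis flavan unit. Cleaving the interflavan bond C4(upper)–C6(lower) (SN1 Friedel–Crafts) and the lower C4–OH (SN1 hydrolysis) leads back to a single protected monomer, the all-cis flavan-3,4-diol, used once as electrophile (4-acetate) and once as nucleophile (4-aryl thioether).
2. The monomer comes from a racemic, stereolabile 3-benzyloxyflavanone by a dynamic kinetic resolution that sets C2, C3 and C4 in one reduction. Both later C4 substitutions are steered to the β-face by the same 2,3-cis pair of substituents.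
3. The flavanone comes from a 2-fluoroaryl α-benzyloxy ketone and the B-ring aldehyde by an aldol/SNAr annulation that forms C2–C3 and O1–C8a and so closes ring C. C2 and O1 enter together as the aldehyde C=O.
4. Enabling feature: C4 of ring C sits on C4a, ortho to C8a of ring A, so a C4 ketone both acidifies C3–H and activates a fluorine on C8a for ipso-substitution. The fluorine is lost in the annulation and the ketone level is removed in the next step.
5. Ring order: rings A and B are bought as benzenoid building blocks; ring C is the only ring made (once, for both units). Then follow the stereocentres, divergence, interflavan bond, lower C4–OH and deprotection.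

Key step: step 4

Remark: flavan numbering is used for both units (O1, C2, C3, C4, C4a, C5–C8, C8a; B-ring atoms primed). "Upper unit" is the flavan whose C4 carries the other flavan; "lower unit" is the flavan-3,4-diol. α is the face of ring C that carries the 2-aryl group, β the opposite face.

**Route**

Step 1
Reactants: 1 3-fluorocatechol (3-fluorobenzene-1,2-diol)
Product: 2 1,2-bis(benzyloxy)-3-fluorobenzene
Conditions: BnBr (2.2 equiv), K2CO3, DMF, 50 °C
Reagents that add atoms: benzyl bromide, BrCc1ccccc1
Why: Williamson ether synthesis on both phenols; benzyl ethers are used throughout because they survive every later step and are removed together at the end.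

Step 2
Reactants: 2 1,2-bis(benzyloxy)-3-fluorobenzene
Product: 3 1,2-bis(benzyloxy)-4-bromo-3-fluorobenzene
Conditions: NBS (1.05 equiv), MeCN, 0 °C to rt
Reagents that add atoms: N-bromosuccinimide, O=C1CCC(=O)N1Br
Why: Electrophilic aromatic bromination, expected para to the 1-benzyloxy group (the only oxygen that can lie in the ring plane, the 2-benzyloxy group being flanked on both sides), which is the position ortho to fluorine that becomes C4a.

Step 3
Reactants: 3 1,2-bis(benzyloxy)-4-bromo-3-fluorobenzene; 4 2-(benzyloxy)-N-methoxy-N-methylacetamide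
Product: 6 2-(benzyloxy)-1-[3,4-bis(benzyloxy)-2-fluorophenyl]ethan-1-one, via aryllithium 5 (not isolated)
Conditions: n-BuLi, THF, −78 °C; then 4, −78 °C; aq NH4Cl
Reagents that add atoms: none
Why: Bromine–lithium exchange followed by Weinreb ketone synthesis: at −78 °C the ortho-fluoroaryllithium 5 is stable against loss of LiF, and the chelated tetrahedral adduct prevents over-addition.

Step 4
Reactants: 6 2-(benzyloxy)-1-[3,4-bis(benzyloxy)-2-fluorophenyl]ethan-1-one; 7 3,4-bis(benzyloxy)benzaldehyde (1.3 equiv)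
Product: 9 rac-3,7,8-tris(benzyloxy)-2-[3,4-bis(benzyloxy)phenyl]-2,3-dihydro-4H-chromen-4-one (2,3-cis/trans mixture), via caesium aldolate 8 (not isolated)
Conditions: Cs2CO3 (2.5 equiv), DMSO, 25 to 70 °C
Reagents that add atoms: none
Why: Proposed new method: the caesium enolate of 6 (only C3 is enolisable, 7 has no α-hydrogen) adds to the aldehyde carbon of 7 to form C2–C3, and the resulting alkoxide 8, whose oxygen is the former aldehyde oxygen (O1), attacks the fluorine-bearing C8a in an intramolecular addition–elimination (SNAr) in which the ortho C4 carbonyl accepts the Meisenheimer charge and fluoride leaves, forming O1–C8a. The closest known reaction types are the base-mediated cyclisation of 1-(2-fluoroaryl)-1,3-diketones to chromones (O-arylation ortho to an acyl group) and the aldol/SNAr and Michael/SNAr domino annulations of activated 2-fluoroaryl carbonyl compounds; what is new is their combination on an α-alkoxy ketone and an aromatic aldehyde to give a 3-oxygenated flavanone on an electron-rich fluoroarene. Ring C closes through a six-membered transition state, 6-exo-trig with respect to the C8a=C8 bond of the arene. C2 and C3 are created without control and on purpose: both stay labile in 9 (C3 by enolisation, C2 by retro-oxa-Michael ring opening), and their configuration is set in step 5. The step needs chemoselectivity for O-arylation over loss of water from the aldol: aldol addition, retro-aldol cleavage and dehydration to the α-benzyloxychalcone are reversible under the conditions (the chalcone re-enters by conjugate addition of the hydroxide it released), whereas loss of fluoride is not, so the manifold should drain into 9. Regiochemistry is fixed because fluorine marks the only ring carbon that can be substituted, and the 3-O-benzyl group rules out a competing five-membered closure through the C3 oxygen.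

Step 5
Reactants: 9 rac-3,7,8-tris(benzyloxy)-2-[3,4-bis(benzyloxy)phenyl]-2,3-dihydro-4H-chromen-4-one
Product: 10 (2R,3R,4R)-3,7,8-tris(benzyloxy)-2-[3,4-bis(benzyloxy)phenyl]-3,4-dihydro-2H-chromen-4-ol (2,3-cis-3,4-cis: 2α-aryl, 3α-OBn, 4α-OH)
Conditions: RuCl[(S,S)-TsDPEN](p-cymene) (2 mol %), HCO2H (3 equiv), DBU (4 equiv), MeCN, 40 °C
Reagents that add atoms: none
Why: Noyori–Ikariya asymmetric transfer hydrogenation run as a dynamic kinetic resolution: C3 epimerises by enolisation and C2 by retro-oxa-Michael/oxa-Michael ring opening under the slight excess of DBU, so all four stereoisomers of 9 interconvert, and the (S,S)-catalyst should deliver hydride to the β-face of C4=O fastest in the isomer whose 3-benzyloxy group is axial and anti to the incoming hydride (Felkin–Anh) and whose 2-aryl group is equatorial on the α-face, giving the all-cis alcohol.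

Step 6
Reactants: 10 (2R,3R,4R)-3,7,8-tris(benzyloxy)-2-[3,4-bis(benzyloxy)phenyl]-3,4-dihydro-2H-chromen-4-ol
Product: 12 (2R,3S,4S)-3,7,8-tris(benzyloxy)-2-[3,4-bis(benzyloxy)phenyl]-4-[(2,6-dimethylphenyl)sulfanyl]-3,4-dihydro-2H-chromene (2,3-cis-3,4-trans: 4β-S), via benzylic cation 11 (not isolated)
Conditions: 2,6-Me2C6H3SH (3 equiv), BF3·OEt2 (0.2 equiv), CH2Cl2, −30 to 0 °C
Reagents that add atoms: 2,6-dimethylbenzenethiol, Cc1cccc(C)c1S
Why: Acid-catalysed SN1 thiolysis through cation 11, which is stabilised by the para 7-benzyloxy group and captured by the thiol on the β-face, anti to the axial 3-benzyloxy group; the hindered aryl thioether is inert to hard Lewis acids and is later activated by AgOTf, which keeps C4 of the future lower unit masked during step 8.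

Step 7
Reactants: 10 (2R,3R,4R)-3,7,8-tris(benzyloxy)-2-[3,4-bis(benzyloxy)phenyl]-3,4-dihydro-2H-chromen-4-ol
Product: 13 (2R,3S,4R)-3,7,8-tris(benzyloxy)-2-[3,4-bis(benzyloxy)phenyl]-3,4-dihydro-2H-chromen-4-yl acetate (2,3-cis-3,4-cis)
Conditions: Ac2O, pyridine, DMAP (cat.), CH2Cl2, rt
Reagents that add atoms: acetic anhydride, CC(=O)OC(C)=O
Why: DMAP-catalysed acylation turns the benzylic C4–OH into a leaving group that a hard silyl Lewis acid ionises while the thioether of 12 stays intact (orthogonal activation).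

Step 8
Reactants: 13 the 4-acetate (electrophile); 12 the 4β-thioether (nucleophile, 3 equiv, excess recovered)
Product: 14 deca-O-benzyl (4β→6)-linked dimer carrying the lower 4β-[(2,6-dimethylphenyl)sulfanyl] group
Conditions: Me3SiOTf (0.2 equiv), 4 Å MS, CH2Cl2, −78 to −40 °C
Reagents that add atoms: none
Why: SN1 Friedel–Crafts alkylation: Me3SiOTf ionises the acetate of 13 to the same C4 benzylic cation through which step 6 runs (compound 11), and C6 of 12 (para to O1 and ortho to the 7-benzyloxy group, the most electron-rich open position, whereas C5 is para only to the twisted 8-benzyloxy group and peri to C4) attacks its β-face anti to the axial 3-benzyloxy group, setting the upper C4 as 4β-aryl (3,4-trans); the excess of 12 suppresses self-condensation, and any thio-group transfer between this cation and 12 is degenerate.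

Step 9
Reactants: 14 the dimer thioether
Product: 16 deca-O-benzyl (4β→6)-linked dimer with free lower 4β-OH, via dimer cation 15 (not isolated)
Conditions: AgOTf (1.5 equiv), NaHCO3, THF/H2O (10:1), 0 °C
Reagents that add atoms: water, O
Why: Thiophilic activation by AgOTf ionises the C4–S bond to cation 15, which water captures on the β-face anti to the axial 3-benzyloxy group, giving the 3,4-trans 4β-alcohol whatever the configuration of the thioether (stereoconvergent SN1 hydrolysis); NaHCO3 keeps the acid-labile benzylic alcohol from re-ionising.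

Step 10
Reactants: 16 the protected dimer alcohol
Product: 17 the target, (2R,3R,4S)-2-(3,4-dihydroxyphenyl)-6-[(2R,3R,4S)-2-(3,4-dihydroxyphenyl)-3,7,8-trihydroxy-3,4-dihydro-2H-chromen-4-yl]-3,4-dihydro-2H-chromene-3,4,7,8-tetrol
Conditions: H2 (1 atm), Pd(OH)2/C, THF/MeOH/H2O, rt
Reagents that add atoms: none
Why: Catalytic hydrogenolysis cleaves all ten O-benzyl groups (eight aryl and two alkyl benzyl ethers) under neutral conditions at 1 atm, under which the secondary C4–OH and the interflavan bond should persist.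

**Compound list**

1 | 3-fluorocatechol (3-fluorobenzene-1,2-diol) | Oc1cccc(F)c1O | starting material
2 | 1,2-bis(benzyloxy)-3-fluorobenzene | Fc1cccc(OCc2ccccc2)c1OCc1ccccc1 | intermediate
3 | 1,2-bis(benzyloxy)-4-bromo-3-fluorobenzene | Fc1c(Br)ccc(OCc2ccccc2)c1OCc1ccccc1 | intermediate
4 | 2-(benzyloxy)-N-methoxy-N-methylacetamide | CON(C)C(=O)COCc1ccccc1 | starting material
5 | [3,4-bis(benzyloxy)-2-fluorophenyl]lithium | Fc1c([Li])ccc(OCc2ccccc2)c1OCc1ccccc1 | intermediate (not isolated)
6 | 2-(benzyloxy)-1-[3,4-bis(benzyloxy)-2-fluorophenyl]ethan-1-one | Fc1c(C(=O)COCc2ccccc2)ccc(OCc2ccccc2)c1OCc1ccccc1 | intermediate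
7 | 3,4-bis(benzyloxy)benzaldehyde | O=Cc1ccc(OCc2ccccc2)c(OCc2ccccc2)c1 | starting material
8 | caesium 2-(benzyloxy)-1-[3,4-bis(benzyloxy)phenyl]-3-[3,4-bis(benzyloxy)-2-fluorophenyl]-3-oxopropan-1-olate (syn/anti mixture, racemic; no stereodescriptors) | [Cs+].[O-]C(c1ccc(OCc2ccccc2)c(OCc2ccccc2)c1)C(OCc1ccccc1)C(=O)c1ccc(OCc2ccccc2)c(OCc2ccccc2)c1F | intermediate (not isolated)
9 | rac-3,7,8-tris(benzyloxy)-2-[3,4-bis(benzyloxy)phenyl]-2,3-dihydro-4H-chromen-4-one (all four stereoisomers, interconverting; no stereodescriptors) | O=C1c2ccc(OCc3ccccc3)c(OCc3ccccc3)c2OC(c2ccc(OCc3ccccc3)c(OCc3ccccc3)c2)C1OCc1ccccc1 | intermediate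
10 | (2R,3R,4R)-3,7,8-tris(benzyloxy)-2-[3,4-bis(benzyloxy)phenyl]-3,4-dihydro-2H-chromen-4-ol (2,3-cis-3,4-cis) | c1cc2c(c(OCc3ccccc3)c1OCc1ccccc1)O[C@H](c1ccc(OCc3ccccc3)c(OCc3ccccc3)c1)[C@H](OCc1ccccc1)[C@@H]2O | intermediate
11 | (2R)-2,3-cis-3,7,8-tris(benzyloxy)-2-[3,4-bis(benzyloxy)phenyl]chroman-4-ylium (benzylic cation) | c1cc2c(c(OCc3ccccc3)c1OCc1ccccc1)O[C@H](c1ccc(OCc3ccccc3)c(OCc3ccccc3)c1)[C@H](OCc1ccccc1)[CH+]2 | intermediate (not isolated)
12 | (2R,3S,4S)-3,7,8-tris(benzyloxy)-2-[3,4-bis(benzyloxy)phenyl]-4-[(2,6-dimethylphenyl)sulfanyl]-3,4-dihydro-2H-chromene (2,3-cis-3,4-trans) | c1cc2c(c(OCc3ccccc3)c1OCc1ccccc1)O[C@H](c1ccc(OCc3ccccc3)c(OCc3ccccc3)c1)[C@H](OCc1ccccc1)[C@H]2Sc1c(C)cccc1C | intermediate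
13 | (2R,3S,4R)-3,7,8-tris(benzyloxy)-2-[3,4-bis(benzyloxy)phenyl]-3,4-dihydro-2H-chromen-4-yl acetate (2,3-cis-3,4-cis) | c1cc2c(c(OCc3ccccc3)c1OCc1ccccc1)O[C@H](c1ccc(OCc3ccccc3)c(OCc3ccccc3)c1)[C@H](OCc1ccccc1)[C@@H]2OC(C)=O | intermediate
14 | deca-O-benzyl dimer thioether: upper unit (2R, 2,3-cis, 4β-aryl) bonded through C4 to C6 of the lower unit (2R, 2,3-cis, 4β-[(2,6-dimethylphenyl)sulfanyl]); all eight phenols and both 3-OH as benzyl ethers | C(c5ccccc5)Oc1ccc([C@H]2Oc3c(ccc(OCc5ccccc5)c3OCc5ccccc5)[C@H](c3cc4c(c(OCc5ccccc5)c3OCc5ccccc5)O[C@H](c3ccc(OCc5ccccc5)c(OCc5ccccc5)c3)[C@H](OCc5ccccc5)[C@H]4Sc5c(C)cccc5C)[C@H]2OCc5ccccc5)cc1OCc5ccccc5 | intermediate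
15 | dimer cation: 14 with the lower C4–S bond ionised (lower chroman-4-ylium) | C(c5ccccc5)Oc1ccc([C@H]2Oc3c(ccc(OCc5ccccc5)c3OCc5ccccc5)[C@H](c3cc4c(c(OCc5ccccc5)c3OCc5ccccc5)O[C@H](c3ccc(OCc5ccccc5)c(OCc5ccccc5)c3)[C@H](OCc5ccccc5)[CH+]4)[C@H]2OCc5ccccc5)cc1OCc5ccccc5 | intermediate (not isolated)
16 | deca-O-benzyl dimer alcohol: as 14 but with free lower 4β-OH (lower unit 2,3-cis-3,4-trans) | C(c5ccccc5)Oc1ccc([C@H]2Oc3c(ccc(OCc5ccccc5)c3OCc5ccccc5)[C@H](c3cc4c(c(OCc5ccccc5)c3OCc5ccccc5)O[C@H](c3ccc(OCc5ccccc5)c(OCc5ccccc5)c3)[C@H](OCc5ccccc5)[C@H]4O)[C@H]2OCc5ccccc5)cc1OCc5ccccc5 | intermediate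
17 | (2R,3R,4S)-2-(3,4-dihydroxyphenyl)-6-[(2R,3R,4S)-2-(3,4-dihydroxyphenyl)-3,7,8-trihydroxy-3,4-dihydro-2H-chromen-4-yl]-3,4-dihydro-2H-chromene-3,4,7,8-tetrol | Oc1ccc([C@H]2Oc3c(ccc(O)c3O)[C@H](c3cc4c(c(O)c3O)O[C@H](c3ccc(O)c(O)c3)[C@H](O)[C@H]4O)[C@H]2O)cc1O | target

**Step count and risks**

Total steps: 10. Longest linear sequence: 9 steps (steps 1 to 5, then 6 or 7, then 8 to 10).

Steps most likely to fail:

1. Step 4 (proposed new method). What may go wrong: dehydration of the aldol and retro-aldol cleavage outrun the ipso-substitution at the electron-rich fluoroarene, so the material stalls at the open-chain stage instead of closing ring C. Fallback with known chemistry, closing ring C at O1–C2 instead: it sets out from aldehyde 7. Claisen–Schmidt condensation (KOH, EtOH) of 7 with 1-[3,4-bis(benzyloxy)-2-hydroxyphenyl]ethan-1-one F1 gives the 2'-hydroxychalcone F2; F1 is made from commercial 2,3,4-trihydroxyacetophenone with BnBr, K2CO3, acetone, the chelated 2-OH staying free. Algar–Flynn–Oyamada oxidation in the cold (H2O2, NaOH, MeOH, 0 °C) should give the racemic trans-dihydroflavonol F3. O-Benzylation with benzyl 2,2,2-trichloroacetimidate and TfOH (cat.) gives the trans isomer of 9, where the route is rejoined (step 5 accepts either isomer).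

2. Step 5. What may go wrong: epimerisation at C2 by ring opening is slow relative to hydride transfer, so mismatched isomers are reduced and diastereomeric and enantiomeric purity erode. Fallback, which decouples racemisation from reduction: it sets out from 9. Transfer hydrogenation with the same catalyst in HCO2H/Et3N (5:2) without DBU lets only C3 epimerise. The (2R) half of the material is then reduced to 10 through its 2,3-cis form, while the (2S)-ketone F4 is left behind (kinetic resolution at C2). F4 is separated, racemised in a separate flask with DBU back to 9 and resubmitted; the route is rejoined at 10.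

3. Step 8. What may go wrong: the ionised electrophile is captured by C6 of another electrophile-derived unit or of the product (oligomerisation), which a moderately nucleophilic pyrogallol-type ring cannot fully outcompete. Fallback, capping the nucleophilic position of the electrophile: it sets out from 13. Bromination with NBS (MeCN, 0 °C) at C6 (para to O1) gives the 6-bromo acetate F5, which cannot act as a nucleophile. Coupling with 12 under the conditions of step 8 gives the bromo dimer thioether F6. AgOTf, NaHCO3, THF/H2O gives the bromo dimer alcohol F7. Hydrogenolysis with H2, Pd(OH)2/C and NaOAc removes the bromine together with the benzyl groups and rejoins the route at 17.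

**Further compounds**

F1 | step 4 | 1-[3,4-bis(benzyloxy)-2-hydroxyphenyl]ethan-1-one | CC(=O)c1ccc(OCc2ccccc2)c(OCc2ccccc2)c1O
F2 | step 4 | (E)-1-[3,4-bis(benzyloxy)-2-hydroxyphenyl]-3-[3,4-bis(benzyloxy)phenyl]prop-2-en-1-one | O=C(/C=C/c1ccc(OCc2ccccc2)c(OCc2ccccc2)c1)c1ccc(OCc2ccccc2)c(OCc2ccccc2)c1O
F3 | step 4 | rac-2,3-trans-7,8-bis(benzyloxy)-2-[3,4-bis(benzyloxy)phenyl]-3-hydroxy-2,3-dihydro-4H-chromen-4-one (racemate, one enantiomer drawn) | O=C1c2ccc(OCc3ccccc3)c(OCc3ccccc3)c2O[C@H](c2ccc(OCc3ccccc3)c(OCc3ccccc3)c2)[C@H]1O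
F4 | step 5 | (2S)-3,7,8-tris(benzyloxy)-2-[3,4-bis(benzyloxy)phenyl]-2,3-dihydro-4H-chromen-4-one (C3 epimers) | O=C1c2ccc(OCc3ccccc3)c(OCc3ccccc3)c2O[C@@H](c2ccc(OCc3ccccc3)c(OCc3ccccc3)c2)C1OCc1ccccc1
F5 | step 8 | (2R)-2,3-cis-3,4-cis-3,7,8-tris(benzyloxy)-2-[3,4-bis(benzyloxy)phenyl]-6-bromo-3,4-dihydro-2H-chromen-4-yl acetate | Brc1cc2c(c(OCc3ccccc3)c1OCc1ccccc1)O[C@H](c1ccc(OCc3ccccc3)c(OCc3ccccc3)c1)[C@H](OCc1ccccc1)[C@@H]2OC(C)=O
F6 | step 8 | 14 with bromine at C6 of the upper unit | C(c5ccccc5)Oc1ccc([C@H]2Oc3c(cc(Br)c(OCc5ccccc5)c3OCc5ccccc5)[C@H](c3cc4c(c(OCc5ccccc5)c3OCc5ccccc5)O[C@H](c3ccc(OCc5ccccc5)c(OCc5ccccc5)c3)[C@H](OCc5ccccc5)[C@H]4Sc5c(C)cccc5C)[C@H]2OCc5ccccc5)cc1OCc5ccccc5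
F7 | step 8 | 16 with bromine at C6 of the upper unit | C(c5ccccc5)Oc1ccc([C@H]2Oc3c(cc(Br)c(OCc5ccccc5)c3OCc5ccccc5)[C@H](c3cc4c(c(OCc5ccccc5)c3OCc5ccccc5)O[C@H](c3ccc(OCc5ccccc5)c(OCc5ccccc5)c3)[C@H](OCc5ccccc5)[C@H]4O)[C@H]2OCc5ccccc5)cc1OCc5ccccc5
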